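## Analysis of the target

The target 19 is the tetradecanoate of a 5,6-epoxy-3-hydroxy-β-ionone. The numbering used for the target and all intermediates is: ring carbons C1 to C6, with C1 the gem-dimethyl carbon, C3 the carbon carrying the ester oxygen, C5 the methyl-bearing and C6 the chain-bearing oxirane carbon; side chain C7=C8–C9(=O)–C10. The skeleton is one cyclohexane fused to an oxirane. It has three stereocentres, C3 (S), C5 (R) and C6 (S). Because the oxirane is cis-fused, only two elements are independent: the configuration at C3 and the face of the epoxide, which lies opposite to the C3 oxygen. C1, C6 and C5 are three contiguous fully substituted carbons, so every bond formed in this region is sterically demanding. The tetrasubstituted epoxide conjugated with the enone is opened or rearranged by acids, the ester is base-labile and the enone is a Michael acceptor, so the last steps have to be neutral. The route rests on the C5–C6 unit: it is tetrasubstituted, sits next to quaternary C1, and has the C3 oxygen in a β,γ relation to it. With C5=C6 as an alkene and C3 as a ketone this is a cyclohex-3-enone, the product pattern of a 2-vinylcyclobutanone ring expansion.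

## Retrosynthetic reasoning

C7=C8 is cut first. Target 19 goes back to epoxy aldehyde 17 and the stabilised ylide 18. The aldehyde has no α-hydrogen, so it can neither epimerise nor eliminate, and a stabilised ylide gives the (E)-enone under neutral conditions. Making the enone last keeps the acid-sensitive vinylogous epoxy ketone out of all earlier steps.

The two C–O bonds of the oxirane are cut next. Aldehyde 17 comes from epoxy alcohol 16 by oxidation, and 16 from allylic alcohol 15 by a Sharpless epoxidation. The C7 hydroxyl is the handle that lets a chiral titanium reagent choose the face of the tetrasubstituted C5=C6 bond, so the anti relation to C3 is set by the reagent and not by the weak bias of a remote substituent.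

The C3 ester bond and the silyl ether are then addressed. Alcohol 15 comes from silyl ether 14 by fluoride cleavage, and 14 from alcohol 12 and myristoyl chloride 13. Acylating while C7 is still silylated distinguishes the two hydroxyls without extra steps, and the long-chain ester then serves as the C3 protecting group to the end.

The C3–H bond is cut. Alcohol 12 comes from the achiral ketone 11 by an enzymatic reduction. The ketone is the only prochiral element of 11, so the whole absolute configuration of the route is introduced here, and the racemic nature of everything before it is of no consequence.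

The key disconnection is C3–C4. Ketone 11 is the 1,3-acyl shift product of cyclobutanone 10, in which C3 is still bonded to C6 and C4 is the CH2 terminus of an isopropenyl group. What is gained is that the six-membered ring with its tetrasubstituted double bond in the right place comes from a four-membered ring that a cycloaddition assembles in one step. The forward reaction has to break the C3–C6 bond selectively and re-form the bond at C4.

The cyclobutanone is cut across C1–C6 and C2–C3. Compound 10 is the [2+2] adduct of vinylketene 9 and isobutylene 8. The polarity of ketene and alkene fixes the regiochemistry, and the bond between the two fully substituted carbons C1 and C6 is made here.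

The ketene is traced to simple materials. Ketene 9 comes from acid chloride 7 by dehydrochlorination, 7 from acid 6, 6 from ester 5 and 5 from hydroxy ester 4. The C6–C7 bond of 4 is made by adding formaldehyde 2 to the α-carbon of dienolate 3, generated from ethyl 3-methylbut-2-enoate 1. This aldol step also moves the double bond into the isopropenyl position that the key step needs.

## Alternatives that were turned down

Alternative 1: The ring is cut at C2–C3 and C1–C6 in a Diels–Alder sense. In the forward direction isobutylene 8 adds across the diene termini of the Lewis-acid-bound pyrone methyl 4-methyl-2-oxo-2H-pyran-3-carboxylate A1 and gives the bridged lactone A2. In its favour, the carbocycle, the C1–C6 bond and, with a chiral Lewis acid, the C3 stereocentre are made in one step, and the lactone bridge ties the C6 carbon substituent to the face of the C3 oxygen. On setting C3 during ring formation it is stronger than the chosen route, which needs a separate reduction. Against it, A1 is an electron-poor diene that wants an electron-rich partner, and 8 is a weak nucleophile that oligomerises under the Lewis acids needed. The 4-methyl group slows the diene further. Enantiocontrol with an alkene that has no coordinating group is unproven. A2 can lose its bridge by cycloreversion on warming. A2 also carries one carbon too many at C6, which must be excised, and its double bond lies at C4=C5 and must be moved. The chosen route offers neutral conditions for ring formation, no surplus carbon, and stereocontrol on an achiral ketone by a step of a well-understood type.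

Alternative 2: The C5–C6 bond and the C6–O bond are cut together. In the forward direction the enolate of the acyclic chloro ester A3 adds through C6 to the tethered C5 methyl ketone, and the resulting alkoxide displaces chloride to give the epoxy ester A4. In its favour, ring and oxirane are closed in one operation, the epoxide needs no separate oxidant, and C3 can come from an enantiopure acyclic precursor. On step count after ring formation it is at least as good as the chosen route. Against it, the C3 silyloxy group of A3 is β to the C5 ketone, so the base needed for the Darzens reaction can eliminate it. The ketone also has its own acidic protons, which quench the ester enolate. The C5–C6 bond would join a fully substituted enolate carbon flanked by quaternary C1 to a ketone, and the aldol step is reversible. The facial relation to C3 depends on a 1,3-induction across a forming ring that cannot be predicted with confidence. The chosen route avoids a base-sensitive β-oxygenated ketone and sets the epoxide face by reagent control.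

Alternative 3: The C4–C5 bond is cut as an aldol. In the forward direction a chiral secondary amine converts the methyl ketone of the triketone A5 into its enamine, which adds to the C5 carbonyl of the 1,2-diketone and gives the hydroxy dione A6. In its favour, the starting material is achiral and acyclic, the asymmetric step is catalytic, and no pressure vessel or thermolysis is needed. In this it is stronger than the chosen route. Against it, the stereocentre set is a tertiary alcohol at C5, far from the final functionality. C7 would still have to be added to the C6 ketone between two fully substituted carbons, the oxirane would have to be closed from a ditertiary diol, and C3 would have to be reduced with diastereocontrol. A5 also has several enolisable positions and electrophilic carbonyls that compete. The chosen route reaches the correctly oxidised ring with C7 already attached and needs only one reduction and one epoxidation for all three stereocentres.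

Key step: step 6

Assumption: a ketoreductase that reduces ketone 11 to the (R)-alcohol 12 is taken to be found by screening a commercial enzyme panel; the enzyme is named only by class.

## Route

Step 1
Reactants: 1 ethyl 3-methylbut-2-enoate; 2 formaldehyde (monomeric, from cracked paraformaldehyde)
Product: 4 ethyl 2-(hydroxymethyl)-3-methylbut-3-enoate (racemic), via lithium dienolate 3 (not isolated)
Conditions: LiN(iPr)2 (1.1 equiv), THF, −78 °C; then CH2O (g), −78 → −40 °C; aq. NH4Cl
Reagents that add atoms: none
Why: Deprotonation of a γ-methyl group gives the extended dienolate 3, which reacts with aldehydes under kinetic control at its α-carbon; this deconjugative aldol addition makes the C6–C7 bond and leaves the double bond as the isopropenyl group needed later. The new stereocentre is racemic and is erased in step 5.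

Step 2
Reactants: 4 ethyl 2-(hydroxymethyl)-3-methylbut-3-enoate
Product: 5 ethyl 2-{[(tert-butyldimethylsilyl)oxy]methyl}-3-methylbut-3-enoate (racemic)
Conditions: tBuMe2SiCl, imidazole, CH2Cl2, 0 °C → rt
Reagents that add atoms: tert-butyldimethylsilyl chloride, CC(C)(C)[Si](C)(C)Cl
Why: Standard silylation of a primary alcohol; the silyl ether is chosen because it should survive ketene generation, neutral thermolysis and aqueous buffer, and can later be removed by fluoride without touching an ester.

Step 3
Reactants: 5 ethyl 2-{[(tert-butyldimethylsilyl)oxy]methyl}-3-methylbut-3-enoate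
Product: 6 2-{[(tert-butyldimethylsilyl)oxy]methyl}-3-methylbut-3-enoic acid (racemic)
Conditions: LiOH·H2O (1.5 equiv), THF/H2O 3:1, 0 °C → rt; then 1 M HCl at 0 °C to pH 4
Reagents that add atoms: lithium hydroxide, [Li+].[OH-]
Why: Ester saponification by acyl substitution; once the carboxylate has formed the α-proton is no longer acidic, and the low temperature limits migration of the double bond or loss of silanolate before that point.

Step 4
Reactants: 6 2-{[(tert-butyldimethylsilyl)oxy]methyl}-3-methylbut-3-enoic acid
Product: 7 2-{[(tert-butyldimethylsilyl)oxy]methyl}-3-methylbut-3-enoyl chloride (racemic, used crude)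
Conditions: 1-chloro-N,N,2-trimethylprop-1-en-1-amine (1.1 equiv), CH2Cl2, 0 °C → rt; evaporation
Reagents that add atoms: 1-chloro-N,N,2-trimethylprop-1-en-1-amine, CC(C)=C(Cl)N(C)C
Why: Acid chloride formation with an α-chloroenamine runs under neutral conditions and releases an inert amide instead of HCl, so the silyl ether and the isopropenyl group should be untouched.

Step 5
Reactants: 7 2-{[(tert-butyldimethylsilyl)oxy]methyl}-3-methylbut-3-enoyl chloride; 8 isobutylene
Product: 10 2-{[(tert-butyldimethylsilyl)oxy]methyl}-3,3-dimethyl-2-(prop-1-en-2-yl)cyclobutan-1-one (racemic), via vinylketene 9 (not isolated)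
Conditions: Et3N (1.5 equiv), isobutylene (about 20 equiv, condensed), PhMe, sealed pressure vessel, slow addition of 7, 80 °C
Reagents that add atoms: none
Why: Dehydrochlorination gives the disubstituted vinylketene 9, which undergoes a thermal ketene–alkene [2+2] cycloaddition across its ketene C=C bond; the electrophilic carbonyl carbon bonds to the CH2 of 8 and the substituted ketene carbon to the carbon that best carries positive charge, which gives the 3,3-dimethyl-2,2-disubstituted cyclobutanone. A disubstituted ketene dimerises slowly, so a large excess of alkene under pressure can compete; any acid chloride that has slipped into conjugation would give the same ketene by γ-deprotonation.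

Step 6
Reactants: 10 2-{[(tert-butyldimethylsilyl)oxy]methyl}-3,3-dimethyl-2-(prop-1-en-2-yl)cyclobutan-1-one
Product: 11 4-{[(tert-butyldimethylsilyl)oxy]methyl}-3,5,5-trimethylcyclohex-3-en-1-one
Conditions: PhMe (0.02 M, degassed), 2,6-di-tert-butyl-4-methylphenol (5 mol%), silanised sealed tube, 190 °C
Reagents that add atoms: none
Why: Heating breaks the C3–C6 bond of 10, the one ring bond that is strained, attached to the carbonyl carbon and attached to a fully substituted allylic carbon, and gives a short-lived acyl/2-methylallyl radical pair. Recombination at the CH2 terminus C4 forms the C3–C4 bond and is driven by loss of the four-membered-ring strain, whereas recombination at C6 only returns 10. The closest known reaction type is the thermal 1,3-acyl shift (formal [1,3]-sigmatropic shift) of 2-vinylcyclobutanones to cyclohex-3-enones. The six-membered ring closes by a four-to-six ring expansion in which the isopropenyl carbons C5 and C4 are inserted between C6 and C3, with the new bond made at the distal allyl carbon so that the double bond ends inside the ring between C5 and C6. No stereocentre is formed; the only one in 10 becomes sp2, so racemic 10 converges on achiral 11. The step needs cleavage of C3–C6 and not C3–C2, which is secured because only C6 gives a tertiary allylic radical. It needs bond formation at C4, which is possible because the isopropenyl rotamer with its CH2 over the carbonyl group places C4 within reach of C3. It also needs the double bond to stay β,γ to the ketone, which is secured by acid- and base-free conditions: protic acid would protonate the isopropenyl group and divert the substrate to a cyclopentanone by a 1,2-acyl shift, and base would move the alkene into conjugation.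

Step 7
Reactants: 11 4-{[(tert-butyldimethylsilyl)oxy]methyl}-3,5,5-trimethylcyclohex-3-en-1-one
Product: 12 (1R)-4-{[(tert-butyldimethylsilyl)oxy]methyl}-3,5,5-trimethylcyclohex-3-en-1-ol
Conditions: (R)-selective ketoreductase, NADP+ (cat.), iPrOH (10% v/v), KH2PO4/K2HPO4 buffer pH 7.0, 30 °C
Reagents that add atoms: none
Why: Enzymatic carbonyl reduction with hydride transfer from NADPH, which is recycled by propan-2-ol; the C3 stereocentre is set by the enzyme pocket, which can tell the sp3 gem-dimethyl flank from the flat methyl-substituted alkene flank. The (R) descriptor of 12 is the spatial arrangement that becomes (3S) in the target once C5 carries oxygen; neutral pH and 30 °C should leave the β,γ-double bond in place.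

Step 8
Reactants: 12 (1R)-4-{[(tert-butyldimethylsilyl)oxy]methyl}-3,5,5-trimethylcyclohex-3-en-1-ol; 13 myristoyl chloride
Product: 14 (1R)-4-{[(tert-butyldimethylsilyl)oxy]methyl}-3,5,5-trimethylcyclohex-3-en-1-yl tetradecanoate
Conditions: pyridine, 4-(dimethylamino)pyridine (cat.), CH2Cl2, 0 °C → rt
Reagents that add atoms: none
Why: Nucleophile-catalysed acylation of a secondary alcohol through the acylpyridinium ion; the C–O bond at C3 is not broken, so the configuration is retained, and the primary hydroxyl is still masked.

Step 9
Reactants: 14 (1R)-4-{[(tert-butyldimethylsilyl)oxy]methyl}-3,5,5-trimethylcyclohex-3-en-1-yl tetradecanoate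
Product: 15 (1R)-4-(hydroxymethyl)-3,5,5-trimethylcyclohex-3-en-1-yl tetradecanoate
Conditions: HF·pyridine, pyridine/THF, 0 °C → rt
Reagents that add atoms: none
Why: Fluoride-driven cleavage of a primary silyl ether; the pyridine buffer keeps the medium mild enough for the ester and the allylic alcohol, and the step is placed before epoxidation so that no epoxide is exposed to HF.

Step 10
Reactants: 15 (1R)-4-(hydroxymethyl)-3,5,5-trimethylcyclohex-3-en-1-yl tetradecanoate
Product: 16 (1R,4S,6R)-1-(hydroxymethyl)-2,2,6-trimethyl-7-oxabicyclo[4.1.0]heptan-4-yl tetradecanoate
Conditions: Ti(OiPr)4 (20 mol%), D-(−)-diethyl tartrate (24 mol%), tBuOOH (2 equiv, in decane), 4 Å molecular sieves, CH2Cl2, −20 °C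
Reagents that add atoms: tert-butyl hydroperoxide, CC(C)(C)OO
Why: Sharpless asymmetric epoxidation: the allylic alkoxide binds to the titanium tartrate complex and the peroxide oxygen is delivered to one face of C5=C6 under reagent control. The (S,S)-tartrate is the antipode that converts (E)-2-alken-1-ols into (2R,3R)-epoxy alcohols; transposed to 15 the same sense of delivery places the oxygen on the ring face opposite to the C3 ester and sets C5 (R) and C6 in the target arrangement, the remote C3 centre having little say.

Step 11
Reactants: 16 (1R,4S,6R)-1-(hydroxymethyl)-2,2,6-trimethyl-7-oxabicyclo[4.1.0]heptan-4-yl tetradecanoate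
Product: 17 (1S,4S,6R)-1-formyl-2,2,6-trimethyl-7-oxabicyclo[4.1.0]heptan-4-yl tetradecanoate
Conditions: [nPr4N][RuO4] (5 mol%), N-methylmorpholine N-oxide (1.5 equiv), 4 Å molecular sieves, CH2Cl2, rt
Reagents that add atoms: none
Why: Ley–Griffith oxidation of a primary alcohol to the aldehyde under neutral, non-acidic conditions that should leave the tetrasubstituted epoxide closed; the aldehyde has no α-hydrogen, so the C6 configuration cannot be lost (the descriptor changes only because of ligand priorities).

Step 12
Reactants: 17 (1S,4S,6R)-1-formyl-2,2,6-trimethyl-7-oxabicyclo[4.1.0]heptan-4-yl tetradecanoate; 18 1-(triphenyl-λ5-phosphanylidene)propan-2-one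
Product: 19 (1S,4S,6R)-2,2,6-trimethyl-1-[(1E)-3-oxobut-1-en-1-yl]-7-oxabicyclo[4.1.0]heptan-4-yl tetradecanoate
Conditions: PhMe, 80 °C
Reagents that add atoms: none
Why: Wittig olefination with a stabilised ylide, which gives the (E)-enone through the more stable oxaphosphetane; the reagent is neutral and non-nucleophilic toward the ester and the epoxide, and no stereocentre is touched.

## Compound list

1 | ethyl 3-methylbut-2-enoate | CCOC(=O)C=C(C)C | starting material
2 | formaldehyde | C=O | starting material
3 | lithium 1-ethoxy-3-methylbuta-1,3-dien-1-olate | [Li+].CCOC([O-])=CC(C)=C | intermediate (not isolated)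
4 | ethyl 2-(hydroxymethyl)-3-methylbut-3-enoate (racemic) | CCOC(=O)C(CO)C(C)=C | intermediate
5 | ethyl 2-{[(tert-butyldimethylsilyl)oxy]methyl}-3-methylbut-3-enoate (racemic) | CCOC(=O)C(CO[Si](C)(C)C(C)(C)C)C(C)=C | intermediate
6 | 2-{[(tert-butyldimethylsilyl)oxy]methyl}-3-methylbut-3-enoic acid (racemic) | OC(=O)C(CO[Si](C)(C)C(C)(C)C)C(C)=C | intermediate
7 | 2-{[(tert-butyldimethylsilyl)oxy]methyl}-3-methylbut-3-enoyl chloride (racemic) | ClC(=O)C(CO[Si](C)(C)C(C)(C)C)C(C)=C | intermediate
8 | isobutylene (2-methylprop-1-ene) | CC(C)=C | starting material
9 | 2-{[(tert-butyldimethylsilyl)oxy]methyl}-3-methylbuta-1,3-dien-1-one | O=C=C(CO[Si](C)(C)C(C)(C)C)C(C)=C | intermediate (not isolated)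
10 | 2-{[(tert-butyldimethylsilyl)oxy]methyl}-3,3-dimethyl-2-(prop-1-en-2-yl)cyclobutan-1-one (racemic) | O=C1CC(C)(C)C1(CO[Si](C)(C)C(C)(C)C)C(C)=C | intermediate
11 | 4-{[(tert-butyldimethylsilyl)oxy]methyl}-3,5,5-trimethylcyclohex-3-en-1-one | O=C1CC(C)=C(CO[Si](C)(C)C(C)(C)C)C(C)(C)C1 | intermediate
12 | (1R)-4-{[(tert-butyldimethylsilyl)oxy]methyl}-3,5,5-trimethylcyclohex-3-en-1-ol | O[C@H]1CC(C)(C)C(CO[Si](C)(C)C(C)(C)C)=C(C)C1 | intermediate
13 | myristoyl chloride (tetradecanoyl chloride) | CCCCCCCCCCCCCC(Cl)=O | starting material
14 | (1R)-4-{[(tert-butyldimethylsilyl)oxy]methyl}-3,5,5-trimethylcyclohex-3-en-1-yl tetradecanoate | CCCCCCCCCCCCCC(=O)O[C@H]1CC(C)(C)C(CO[Si](C)(C)C(C)(C)C)=C(C)C1 | intermediate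
15 | (1R)-4-(hydroxymethyl)-3,5,5-trimethylcyclohex-3-en-1-yl tetradecanoate | CCCCCCCCCCCCCC(=O)O[C@H]1CC(C)(C)C(CO)=C(C)C1 | intermediate
16 | (1R,4S,6R)-1-(hydroxymethyl)-2,2,6-trimethyl-7-oxabicyclo[4.1.0]heptan-4-yl tetradecanoate | CCCCCCCCCCCCCC(=O)O[C@H]1CC(C)(C)[C@]2(CO)O[C@]2(C)C1 | intermediate
17 | (1S,4S,6R)-1-formyl-2,2,6-trimethyl-7-oxabicyclo[4.1.0]heptan-4-yl tetradecanoate | CCCCCCCCCCCCCC(=O)O[C@H]1CC(C)(C)[C@]2(C=O)O[C@]2(C)C1 | intermediate
18 | 1-(triphenyl-λ5-phosphanylidene)propan-2-one | CC(=O)C=P(c1ccccc1)(c1ccccc1)c1ccccc1 | starting material
19 | (1S,4S,6R)-2,2,6-trimethyl-1-[(1E)-3-oxobut-1-en-1-yl]-7-oxabicyclo[4.1.0]heptan-4-yl tetradecanoate, (3S,5R,6S) in the numbering used above | CCCCCCCCCCCCCC(=O)O[C@H]1CC(C)(C)[C@]2(/C=C/C(C)=O)O[C@]2(C)C1 | target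

## Step count and least certain steps

Total step count: 12. Longest linear sequence: 12 steps, from 1 to 19.

Step 6 (key step). The acyl/allyl pair may fragment into a ketene and a diene, or 10 may revert to 9 and 8, at the temperature that the shift needs; both are favoured by entropy. Traces of acid or base on the glass may also move the double bond of 11 into conjugation. The fallback replaces the thermal shift by an anionic ring expansion, sets out from 10 and returns at 11:
- LiAlH4 in Et2O at −78 °C reduces the ketone to 2-{[(tert-butyldimethylsilyl)oxy]methyl}-3,3-dimethyl-2-(prop-1-en-2-yl)cyclobutan-1-ol F1.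
- Bu4NF in THF removes the silyl group and gives 2-(hydroxymethyl)-3,3-dimethyl-2-(prop-1-en-2-yl)cyclobutan-1-ol F2. A free alkoxide cannot be expelled from the allyl anion that follows, whereas a silanolate could.
- KH with 18-crown-6 in THF forms the dialkoxide. The ring alkoxide breaks the C3–C6 bond heterolytically and the allyl anion adds back to the aldehyde through C4 (alkoxide-accelerated vinylcyclobutane rearrangement), giving racemic 4-(hydroxymethyl)-3,5,5-trimethylcyclohex-3-en-1-ol F3.
- Selective silylation of the primary hydroxyl (tert-butyldimethylsilyl chloride, imidazole, −20 °C) gives racemic 4-{[(tert-butyldimethylsilyl)oxy]methyl}-3,5,5-trimethylcyclohex-3-en-1-ol F4.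
- Oxidation with Dess–Martin periodinane buffered with NaHCO3 gives 11.

Step 5. The vinylketene may be too weak an electrophile for an unactivated alkene, so that oligomerisation of the ketene overtakes the cycloaddition; the bond between the two fully substituted carbons C1 and C6 is also slow to form. The fallback uses a keteniminium ion in place of the ketene, sets out from 7 and returns at 10:
- Me2NH in CH2Cl2 gives 2-{[(tert-butyldimethylsilyl)oxy]methyl}-N,N,3-trimethylbut-3-enamide F5.
- (CF3SO2)2O and 2,4,6-trimethylpyridine in 1,2-dichloroethane convert F5 into N-(2-{[(tert-butyldimethylsilyl)oxy]methyl}-3-methylbuta-1,3-dien-1-ylidene)-N-methylmethanaminium trifluoromethanesulfonate F6.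
- F6 is far more electrophilic than 9 and adds to 8 in a stepwise [2+2] cycloaddition, giving N-[2-{[(tert-butyldimethylsilyl)oxy]methyl}-3,3-dimethyl-2-(prop-1-en-2-yl)cyclobutylidene]-N-methylmethanaminium trifluoromethanesulfonate F7.
- Aqueous NaHCO3 hydrolyses F7 to 10.

Step 7. The two flanks of the ketone are similar in size, so hydride delivery may show poor facial discrimination, and the bulky lipophilic substrate may bind poorly to the enzyme. The fallback replaces asymmetric reduction by a kinetic resolution that installs the ester at the same time, sets out from 11 and returns at 14: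
- NaBH4 in MeOH at 0 °C gives the racemic alcohol 4-{[(tert-butyldimethylsilyl)oxy]methyl}-3,5,5-trimethylcyclohex-3-en-1-ol F4, the compound already met in the fallback to step 6.
- Lipase from Burkholderia cepacia with vinyl tetradecanoate in tBuOMe acylates one enantiomer. By analogy with lipase resolutions of related 3-hydroxy ionone alcohols the (R)-alcohol is expected to react, which gives 14 directly.
- The unreacted (1S)-4-{[(tert-butyldimethylsilyl)oxy]methyl}-3,5,5-trimethylcyclohex-3-en-1-ol F8 is separated, oxidised back to 11 and recycled.

Step 10. Epoxidation of the crowded tetrasubstituted alkene may be slow, facial selectivity may erode if the substrate binds poorly to the titanium tartrate complex, and the titanium alkoxide may open the tetrasubstituted epoxide.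

## Further compounds

F1 | step 6 | 2-{[(tert-butyldimethylsilyl)oxy]methyl}-3,3-dimethyl-2-(prop-1-en-2-yl)cyclobutan-1-ol (racemic, mixture of diastereomers) | OC1CC(C)(C)C1(CO[Si](C)(C)C(C)(C)C)C(C)=C
F2 | step 6 | 2-(hydroxymethyl)-3,3-dimethyl-2-(prop-1-en-2-yl)cyclobutan-1-ol (racemic, mixture of diastereomers) | OC1CC(C)(C)C1(CO)C(C)=C
F3 | step 6 | 4-(hydroxymethyl)-3,5,5-trimethylcyclohex-3-en-1-ol (racemic) | OC1CC(C)=C(CO)C(C)(C)C1
F4 | step 6 | 4-{[(tert-butyldimethylsilyl)oxy]methyl}-3,5,5-trimethylcyclohex-3-en-1-ol (racemic) | OC1CC(C)=C(CO[Si](C)(C)C(C)(C)C)C(C)(C)C1
F5 | step 5 | 2-{[(tert-butyldimethylsilyl)oxy]methyl}-N,N,3-trimethylbut-3-enamide (racemic) | CN(C)C(=O)C(CO[Si](C)(C)C(C)(C)C)C(C)=C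
F6 | step 5 | N-(2-{[(tert-butyldimethylsilyl)oxy]methyl}-3-methylbuta-1,3-dien-1-ylidene)-N-methylmethanaminium trifluoromethanesulfonate | C[N+](C)=C=C(CO[Si](C)(C)C(C)(C)C)C(C)=C.[O-]S(=O)(=O)C(F)(F)F
F7 | step 5 | N-[2-{[(tert-butyldimethylsilyl)oxy]methyl}-3,3-dimethyl-2-(prop-1-en-2-yl)cyclobutylidene]-N-methylmethanaminium trifluoromethanesulfonate (racemic) | C[N+](C)=C1CC(C)(C)C1(CO[Si](C)(C)C(C)(C)C)C(C)=C.[O-]S(=O)(=O)C(F)(F)F
F8 | step 7 | (1S)-4-{[(tert-butyldimethylsilyl)oxy]methyl}-3,5,5-trimethylcyclohex-3-en-1-ol | O[C@@H]1CC(C)(C)C(CO[Si](C)(C)C(C)(C)C)=C(C)C1
A1 | alternative 1 | methyl 4-methyl-2-oxo-2H-pyran-3-carboxylate | O=C1OC=CC(C)=C1C(=O)OC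
A2 | alternative 1 | methyl (1S,4R)-5,8,8-trimethyl-3-oxo-2-oxabicyclo[2.2.2]oct-5-ene-4-carboxylate | O=C1O[C@H]2CC(C)(C)[C@]1(C(=O)OC)C(C)=C2
A3 | alternative 2 | tert-butyl (5S)-5-[(tert-butyldimethylsilyl)oxy]-2-chloro-3,3-dimethyl-7-oxooctanoate (mixture of C2 epimers) | CC(=O)C[C@@H](O[Si](C)(C)C(C)(C)C)CC(C)(C)C(Cl)C(=O)OC(C)(C)C
A4 | alternative 2 | tert-butyl (1S,4S,6R)-4-[(tert-butyldimethylsilyl)oxy]-2,2,6-trimethyl-7-oxabicyclo[4.1.0]heptane-1-carboxylate | CC(C)(C)[Si](C)(C)O[C@H]1CC(C)(C)[C@]2(C(=O)OC(C)(C)C)O[C@]2(C)C1
A5 | alternative 3 | 4,4-dimethylheptane-2,3,6-trione | CC(=O)CC(C)(C)C(=O)C(C)=O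
A6 | alternative 3 | (2R)-2-hydroxy-2,6,6-trimethylcyclohexane-1,4-dione | O=C1CC(C)(C)C(=O)[C@](C)(O)C1
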